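## Structural features

The target is a flavone. Benzene ring A is fused through C4a–C8a to the 4-pyranone ring C, which carries phenyl ring B at C2. Ring A holds a phloroglucinol pattern in three different forms: the ring oxygen O1 at C8a, a methyl ether at C5 and a free phenol at C7, with hydrogen only at C8. C6 lies between the two exocyclic oxygens and para to C8a, and it is bonded to C2' of an otherwise unsubstituted N-methylpiperidine.

C2' is the only stereocentre and is S (N1' > C6 > C3' > H). It has no stereogenic neighbour, so nothing in the molecule can relay its configuration and it must be set absolutely.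

C2' is also the weak point. It is a benzylic amine carbon on an arene with donor oxygens ortho, ortho and para, and with the 7-OH it forms a phenolic Mannich base. Heterolysis of C2'–N1' followed by re-closure would therefore racemise it, through a trialkoxybenzyl cation in acid or an ortho-quinone methide from the zwitterion. This happens most easily while ring A still lacks the electron-withdrawing C4 carbonyl. Other sensitive groups are the 5-OMe peri to C4=O (lost to Lewis acids), the reducible C2=C3 enone, and the basic, oxidisable tertiary amine.

The real difficulty is twofold. One part is absolute control at a carbon shielded by two ortho substituents. The other is the choice between the two methine positions of ring A, both flanked by two oxygens, because building ring C on the wrong one gives the 5-hydroxy-7-methoxy isomer.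

The key step exploits two facts. C2' hangs on the ring A carbon that corresponds to the formyl-bearing carbon of a 2,4,6-trioxygenated benzaldehyde, and C3'–C6' is an unbranched four-carbon chain ending at N1'. An aldimine carbon can therefore take C3' as a nucleophile, and its nitrogen can afterwards take C6' as an electrophile.

## Logic of the disconnections

**20 from 19.** Only the O–Si bond on the C7 oxygen is involved and no skeletal bond is cut. The phenol stays masked to the end because, once free, it completes the Mannich-base array around C2' and makes the compound zwitterionic. The gain is that every earlier intermediate is a lipophilic, non-phenolic amine. The forward step must cleave an aryl silyl ether without exposing ring C or C2' to strong base.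

**19 from 17.** The O1–C2 bond is cut, which opens ring C to an aryl alkynyl ketone whose O1 is still an acetal. C2 is the β-carbon of that ynone and O1 sits ortho to the ketone, so the bond forms by intramolecular conjugate addition with no new atoms. One ring disappears. The demand is 6-endo rather than 5-exo closure, and an acetal cleavage that spares the C5 methyl ether and C2'.

**17 from 11 and 15.** The C4a–C4 bond is cut into an arene nucleophile and an acyl donor. C4a lies between the methyl ether and the MOM acetal, the site of cooperative ortho-metalation, whereas C8 lies beside a bulky silyl ether that does not coordinate. The protecting groups already present thus answer the regiochemical question. The molecule falls into two halves of similar size. The demands are a tertiary, non-electrophilic nitrogen, a MOM group that is still in place, and an acyl donor that stops at the ketone.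

**15 from 12 and 13.** The C3–C4 bond between the alkyne carbon and the carbonyl carbon is cut. A terminal alkyne is the natural nucleophile, and a carbamoyl chloride delivers C4 already at the amide level. Both pieces are simple. The demand is a single acylation without a second addition.

**11 from 9.** N1'–CH3 is cut and the N–S bond of the auxiliary is restored. The auxiliary has done its work and nitrogen needs its methyl group before any organolithium is used. No skeletal simplification results, only the link to the key step. The demand is N–S cleavage by acid so brief and cold that the MOM acetal and the C2'–N1' bond stay intact, with methylation carried out while ring A has no free phenol.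

**9 from 5 and 7.** C2'–C3' and N1'–C6' are cut together. This removes the piperidine ring and the only stereocentre in one move and leaves a planar aldimine and a bifunctional C4 reagent. The cut is made here because the stereogenic sulfur then sits one atom from the reacting carbon. The demands are face-selective addition to a doubly ortho-substituted imine, a carbon–metal bond that tolerates its own chloride, and an N-alkylation that is triggered only after the addition.

**7 from 6.** The C–Mg bond is traced back to C–Br. The two halogens differ enough for selective insertion. The demand is a low preparation temperature and prompt use.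

**5 from 3 and 4.** The C2'=N1' bond is cut into a carbonyl and an amine component. All chirality now resides in a purchasable auxiliary. The demand is a dehydrating Lewis acid strong enough for an electron-rich, hindered aldehyde yet harmless to the silyl ether.

**3 from 2, and 2 from 1.** The O–Si bond at the future C7 oxygen and the O–CH2 bond at the future O1 are cut in turn. In 1 the hydroxyl next to the formyl group is hydrogen-bonded and the para hydroxyl is not, so the two differ in reactivity. The demand is one clean mono-alkylation before the silylation.

## Other disconnections considered

**Alternative 1:**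

- **Cut and forward step.** The cut removes N1'–C2' and C2'–C3' at once and leaves C4'–C5' for a metathesis. Flavone aldehyde A2, N-methylallylamine A3 and pinacol allylboronate A4 would meet in an asymmetric Petasis borono-Mannich allylation under a chiral biphenol catalyst to give diene A1. Ring-closing metathesis would give tetrahydropyridine A5, and saturation of C4'=C5' would give the target.
- **In its favour.** Rings A, B and C are complete before the stereocentre appears. The N-methyl group arrives with A3, so no nitrogen protecting group is handled. The 7-OH next to the formyl group is exactly the hydroxyl such reactions need to form the reactive boronate. Chirality comes from a catalyst. On this last point, and on the number of steps after A2 (three), it is better than the chosen plan.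
- **Against it.** The same phenol can carry the allyl transfer without the chiral diol, so an unselective background path competes with catalyst control. The product would be an enantiomer mixture that chromatography cannot upgrade, whereas 9 is one of two separable diastereomers. A2 is not a catalogue compound, and formylating the parent flavone has to choose between C6 and C8, which brings back the ring A problem without differentiated protecting groups. The ruthenium carbene would need the amine of A1 masked as a salt. The last reduction must distinguish C4'=C5' from the C2=C3 enone and must not hydrogenolyse C2'–N1'.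
- **Comparison.** Both plans add a carbon nucleophile to a C=N bond at C2' through a cyclic, oxygen-bound array, so they are equals in bond logic. The chosen plan differs in tying the controlling oxygen to a stereogenic sulfur next to the reacting centre.

**Alternative 2:**

- **Cut and forward step.** The cut is C7–C8, which dissolves ring A into a polyketide-like chain on a preformed pyranone. A strong base would deprotonate the C8 methyl group of pyranone keto ester A7. The carbanion would attack the ester carbon C7 in a 6-exo-trig Claisen condensation, and tautomerisation would give dihydroxyflavone A6.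
- **In its favour.** The substituents of ring A are placed by acyclic connectivity, so there is no choice between arene positions. On ring A regiochemistry it is better than the chosen plan. The stereocentre would be bought with the piperidine building block rather than made, which is equal or better.
- **Against it.** C6–H of A7 lies between two carbonyl groups and is far more acidic than the methyl group, so a dianion is needed. N1' is β to both carbonyls, so the C6 enolate can expel and re-add the carbamate nitrogen, which endangers C2' in the very step that should preserve it. The pyranone is open to ring cleavage by base.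
- **After the closure.** The 5-OH is hydrogen-bonded to C4=O and is the less reactive phenol. The required 5-O-methylation would therefore need 7-O protection, methylation and deprotection. The carbamate must be exchanged for methyl in two further steps, because hydride reduction would not spare the enone.
- **Comparison.** That is about five steps after the key step against four linear steps here, and A7 itself needs a multistep assembly.

**Alternative 3:**

- **Cut and forward step.** The cuts are C4a–C4, C4–C3 and O1–C2, that is, all of ring C that alkyne 12 does not bring. Iodophenol A9, carbon monoxide A10 and 12 would combine under zerovalent palladium in a secondary-amine medium. The sequence is oxidative addition at C4a–I, insertion of A10, acyl transfer to the alkyne terminus and closure of O1 on C2. It would give silyl flavone A8, the same compound as 19.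
- **In its favour.** It forms three bonds and a ring in one operation, uses 12 directly without step 7 and needs no organolithium. In bonds per step and in convergence it is better than steps 8 and 9. With the same telescoping it is equal in linear length and one step shorter in total.
- **Against it.** It says nothing about C2'. The chiral aryl piperidine must come from a step such as step 5, so it is a partner of the chosen key step rather than a rival.
- **Regiochemistry of the iodide.** Iodine must sit exactly between OMe and OH. Electrophilic iodination of the phenol has two open ortho positions. Only the bulk of the silyl group favours the wanted one, while the other is para to the stronger methoxy donor. Double iodination and amine oxidation are further loss channels.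
- **Other drawbacks.** The phenol must be freed while ring A is at its most electron-rich, which means longer acid contact for C2'–N1' and a formaldehyde methylation on a free, Mannich-active phenol. The doubly flanked iodide slows oxidative addition, and coupling without A10 or 5-exo closure can compete.
- **Use here.** The chosen plan keeps a close relative of this reaction in reserve for step 8.

Key step: step 5

Assumption: 1 and 13 are taken to be purchasable. Target atoms carry flavone numbers (O1 to C8a) and piperidine atoms carry primed numbers.

## Steps

Step 1
Reactants: 1 2,4-dihydroxy-6-methoxybenzaldehyde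
Product: 2 2-hydroxy-6-methoxy-4-(methoxymethoxy)benzaldehyde
Conditions: MOMCl (1.05 equiv), i-Pr2NEt, CH2Cl2, 0 °C
Reagents that add atoms: chloromethyl methyl ether, COCCl
Why: O-alkylation of a phenol with an α-chloro ether; the 4-OH is free and the more acidic, whereas the 2-OH is tied to the formyl oxygen by a hydrogen bond and reacts much more slowly, so one equivalent of reagent should stop at 2.

Step 2
Reactants: 2 2-hydroxy-6-methoxy-4-(methoxymethoxy)benzaldehyde
Product: 3 2-methoxy-4-(methoxymethoxy)-6-(triisopropylsilyloxy)benzaldehyde
Conditions: TIPSCl, imidazole, DMF, rt
Reagents that add atoms: triisopropylsilyl chloride, CC(C)[Si](Cl)(C(C)C)C(C)C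
Why: Imidazole-promoted silylation of the remaining phenol under near-neutral conditions that keep the acetal and the aldehyde; TIPS is chosen because it is bulky, does not coordinate metals and outlasts Grignard reagent, amide base, brief acid and butyllithium.

Step 3
Reactants: 3 2-methoxy-4-(methoxymethoxy)-6-(triisopropylsilyloxy)benzaldehyde; 4 (R)-2-methylpropane-2-sulfinamide
Product: 5 (R,E)-N-[2-methoxy-4-(methoxymethoxy)-6-(triisopropylsilyloxy)benzylidene]-2-methylpropane-2-sulfinamide
Conditions: Ti(OEt)4 (2 equiv), THF, 60 °C
Reagents that add atoms: none
Why: Lewis-acid-mediated condensation of an aldehyde with tert-butanesulfinamide; Ti(OEt)4 activates the electron-rich, hindered formyl group and takes up the water, aldimines of this class form as the E isomer only, and sulfur is not touched, so 5 keeps the R configuration.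

Step 4
Reactants: 6 1-bromo-4-chlorobutane
Product: 7 4-chlorobutylmagnesium bromide (ether solution, titrated and used the same day)
Conditions: Mg turnings, cat. I2, Et2O, 20–30 °C
Reagents that add atoms: magnesium, [Mg]
Why: Grignard formation by insertion of magnesium into the weaker C–Br bond; the primary C–Cl bond is inert at this temperature, and self-alkylation to a four-membered ring or Wurtz-type coupling is slow in the cold.

Step 5
Reactants: 5 (R,E)-N-[2-methoxy-4-(methoxymethoxy)-6-(triisopropylsilyloxy)benzylidene]-2-methylpropane-2-sulfinamide; 7 4-chlorobutylmagnesium bromide
Product: 9 (S)-2-[2-methoxy-4-(methoxymethoxy)-6-(triisopropylsilyloxy)phenyl]-1-[(R)-tert-butylsulfinyl]piperidine, via bromomagnesium chloroalkyl sulfinamide 8 (not isolated)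
Conditions: 7 (1.5 equiv, Et2O) into 5, toluene, −60 → −20 °C; then KN(SiMe3)2 (toluene), THF, −20 → 40 °C
Reagents that add atoms: none
Why: Diastereoselective 1,2-addition of a Grignard reagent to an N-tert-butanesulfinyl aldimine followed by intramolecular N-alkylation, the known ω-haloalkyl Grignard route to 2-substituted pyrrolidines and piperidines. In toluene/ether, magnesium binds the sulfinyl oxygen and passes the alkyl group to carbon through a six-membered chair (Mg, O, S, N1', C2', C3') in which tert-butyl and the aryl group of the E-imine are equatorial; for the (R)-sulfinyl group this exposes the Si face, so C2' of 8 should be S (N > aryl > CH2). The C–Mg bond adds to C=N well below the temperature at which it attacks a C–Cl bond, which secures the chemoselectivity. Nitrogen in 8 is held too tightly by magnesium to alkylate, so KN(SiMe3)2 and THF are added to loosen it, and the nitrogen anion then displaces chloride at C6' in a 6-exo-tet SN2 closure that does not touch C2'; toluene is used instead of a chlorinated solvent so that the base can go into the same flask. Of the two ortho oxygens only OMe can bind magnesium, since the silyl ether is too hindered and too weakly basic, and the weakly coordinating medium should keep the sulfinyl-bound chair ahead of an N,OMe chelate with open attack. The base is non-nucleophilic, so the aryl silyl ether and the acetal should survive. The product and its C2' epimer are diastereomers and can be separated on silica, so a minor isomer need not be carried on.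

Step 6
Reactants: 9 (S)-2-[2-methoxy-4-(methoxymethoxy)-6-(triisopropylsilyloxy)phenyl]-1-[(R)-tert-butylsulfinyl]piperidine
Product: 11 (S)-2-[2-methoxy-4-(methoxymethoxy)-6-(triisopropylsilyloxy)phenyl]-1-methylpiperidine, via secondary amine hydrochloride 10 (not isolated)
Conditions: HCl (4 M in dioxane, 2.2 equiv), MeOH, 0 °C, 20 min, evaporate cold; then Et3N, 37% aq. HCHO, NaBH(OAc)3, CH2Cl2, 0 °C → rt
Reagents that add atoms: formaldehyde, C=O
Why: Acid methanolysis of a sulfinamide (protonation at N, attack of MeOH at S) is fast at 0 °C, whereas exchange of an aryl MOM acetal needs an oxocarbenium ion and is slow with two equivalents of acid in the cold, so only N–S should break. Reductive amination of the freed secondary amine with formaldehyde then gives the tertiary amine. Ring A has no free phenol at this stage, which suppresses Mannich aminomethylation, and the short cold acid contact should leave C2' untouched.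

Step 7
Reactants: 12 phenylacetylene; 13 N-methoxy-N-methylcarbamoyl chloride
Product: 15 N-methoxy-N-methyl-3-phenylprop-2-ynamide, via lithium phenylacetylide 14 (not isolated)
Conditions: n-BuLi, THF, −78 °C; then 13, −78 → 0 °C
Reagents that add atoms: none
Why: Acylation of a lithium acetylide with a carbamoyl chloride; chloride is by far the better leaving group, and the N-methoxy-N-methylamide formed resists a second addition, so the reaction should stop at 15.

Step 8
Reactants: 11 (S)-2-[2-methoxy-4-(methoxymethoxy)-6-(triisopropylsilyloxy)phenyl]-1-methylpiperidine; 15 N-methoxy-N-methyl-3-phenylprop-2-ynamide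
Product: 17 1-{2-methoxy-6-(methoxymethoxy)-3-[(S)-1-methylpiperidin-2-yl]-4-(triisopropylsilyloxy)phenyl}-3-phenylprop-2-yn-1-one, via aryllithium 16 (not isolated)
Conditions: n-BuLi, TMEDA, THF, −78 → 0 °C; then 15, −78 → −30 °C
Reagents that add atoms: none
Why: Directed ortho-metalation followed by Weinreb ketone synthesis. The C–H between OMe and OMOM is acidified by both oxygens and the acetal brings in the base, whereas the other ring C–H lies under the TIPS group, which neither binds lithium nor leaves room for the base. The amide stops at the ketone stage, and the C2'–H on an electron-rich arene is not acidic enough to be touched.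

Step 9
Reactants: 17 1-{2-methoxy-6-(methoxymethoxy)-3-[(S)-1-methylpiperidin-2-yl]-4-(triisopropylsilyloxy)phenyl}-3-phenylprop-2-yn-1-one
Product: 19 (S)-5-methoxy-6-(1-methylpiperidin-2-yl)-7-(triisopropylsilyloxy)flavone, via hydroxyaryl ynone 18 (not isolated)
Conditions: 2 M HCl in MeOH, 40 °C; NaHCO3 work-up
Reagents that add atoms: none
Why: Acid-catalysed acetal methanolysis frees O1, and phenol 18 adds to the acid-activated ynone at C2 in a 6-endo-dig oxa-Michael closure, the known acid route from o-hydroxyaryl ynones to flavones; any HCl or MeOH adduct of the triple bond ends in the same flavone by addition–elimination. The ketone now draws on the three ring A oxygens and the amine is protonated, so C2'–N1' ionisation is harder here than it would be in 9 to 11; early loss of TIPS would only anticipate step 10.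

Step 10
Reactants: 19 (S)-5-methoxy-6-(1-methylpiperidin-2-yl)-7-(triisopropylsilyloxy)flavone
Product: 20 (S)-7-hydroxy-5-methoxy-6-(1-methylpiperidin-2-yl)flavone (target)
Conditions: Bu4NF, AcOH (1:1), THF, 0 °C
Reagents that add atoms: none
Why: Fluoride-induced cleavage of an aryl silyl ether, driven by the Si–F bond; acetic acid buffers the phenoxide, so the enone, the 5-OMe and the Mannich-base carbon C2' see neither strong base nor heat.

## Compound list

1 | 2,4-dihydroxy-6-methoxybenzaldehyde | COc1cc(O)cc(O)c1C=O | starting material
2 | 2-hydroxy-6-methoxy-4-(methoxymethoxy)benzaldehyde | COc1cc(OCOC)cc(O)c1C=O | intermediate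
3 | 2-methoxy-4-(methoxymethoxy)-6-(triisopropylsilyloxy)benzaldehyde | COc1cc(OCOC)cc(O[Si](C(C)C)(C(C)C)C(C)C)c1C=O | intermediate
4 | (R)-2-methylpropane-2-sulfinamide | CC(C)(C)[S@@](=O)N | starting material
5 | (R,E)-N-[2-methoxy-4-(methoxymethoxy)-6-(triisopropylsilyloxy)benzylidene]-2-methylpropane-2-sulfinamide | CC(C)(C)[S@@](=O)/N=C/c1c(OC)cc(OCOC)cc1O[Si](C(C)C)(C(C)C)C(C)C | intermediate
6 | 1-bromo-4-chlorobutane | ClCCCCBr | starting material
7 | 4-chlorobutylmagnesium bromide | ClCCCC[Mg]Br | intermediate
8 | bromomagnesium salt of (R)-N-{(S)-5-chloro-1-[2-methoxy-4-(methoxymethoxy)-6-(triisopropylsilyloxy)phenyl]pentyl}-2-methylpropane-2-sulfinamide | COc1cc(OCOC)cc(O[Si](C(C)C)(C(C)C)C(C)C)c1[C@H](CCCCCl)N([Mg]Br)[S@](=O)C(C)(C)C | intermediate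
9 | (S)-2-[2-methoxy-4-(methoxymethoxy)-6-(triisopropylsilyloxy)phenyl]-1-[(R)-tert-butylsulfinyl]piperidine | COc1cc(OCOC)cc(O[Si](C(C)C)(C(C)C)C(C)C)c1[C@@H]1CCCCN1[S@](=O)C(C)(C)C | intermediate
10 | (S)-2-[2-methoxy-4-(methoxymethoxy)-6-(triisopropylsilyloxy)phenyl]piperidine hydrochloride | COc1cc(OCOC)cc(O[Si](C(C)C)(C(C)C)C(C)C)c1[C@@H]1CCCCN1.Cl | intermediate
11 | (S)-2-[2-methoxy-4-(methoxymethoxy)-6-(triisopropylsilyloxy)phenyl]-1-methylpiperidine | COc1cc(OCOC)cc(O[Si](C(C)C)(C(C)C)C(C)C)c1[C@@H]1CCCCN1C | intermediate
12 | phenylacetylene | C#Cc1ccccc1 | starting material
13 | N-methoxy-N-methylcarbamoyl chloride | CON(C)C(=O)Cl | starting material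
14 | lithium phenylacetylide | [Li]C#Cc1ccccc1 | intermediate
15 | N-methoxy-N-methyl-3-phenylprop-2-ynamide | CON(C)C(=O)C#Cc1ccccc1 | intermediate
16 | {2-methoxy-6-(methoxymethoxy)-3-[(S)-1-methylpiperidin-2-yl]-4-(triisopropylsilyloxy)phenyl}lithium | COc1c([Li])c(OCOC)cc(O[Si](C(C)C)(C(C)C)C(C)C)c1[C@@H]1CCCCN1C | intermediate
17 | 1-{2-methoxy-6-(methoxymethoxy)-3-[(S)-1-methylpiperidin-2-yl]-4-(triisopropylsilyloxy)phenyl}-3-phenylprop-2-yn-1-one | COc1c(C(=O)C#Cc2ccccc2)c(OCOC)cc(O[Si](C(C)C)(C(C)C)C(C)C)c1[C@@H]1CCCCN1C | intermediate
18 | 1-{6-hydroxy-2-methoxy-3-[(S)-1-methylpiperidin-2-yl]-4-(triisopropylsilyloxy)phenyl}-3-phenylprop-2-yn-1-one | COc1c(C(=O)C#Cc2ccccc2)c(O)cc(O[Si](C(C)C)(C(C)C)C(C)C)c1[C@@H]1CCCCN1C | intermediate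
19 | (S)-5-methoxy-6-(1-methylpiperidin-2-yl)-7-(triisopropylsilyloxy)flavone | COc1c([C@@H]2CCCCN2C)c(O[Si](C(C)C)(C(C)C)C(C)C)cc2oc(-c3ccccc3)cc(=O)c12 | intermediate
20 | (S)-7-hydroxy-5-methoxy-6-(1-methylpiperidin-2-yl)flavone | COc1c([C@@H]2CCCCN2C)c(O)cc2oc(-c3ccccc3)cc(=O)c12 | target

## Step count and least certain steps

Total step count: 10 (steps 4 and 7 are one-step side branches).
Longest linear sequence: 8 steps from 1 (steps 1, 2, 3, 5, 6, 8, 9, 10).

**Step 5 (key step).**

- **Facial selectivity.** The most likely failure is poor or reversed facial selectivity. The ortho OMe can draw magnesium into a six-membered chelate with N1'. This frees the sulfinyl oxygen and lets a second molecule of reagent attack in an open arrangement. The twist of the doubly ortho-substituted aryl group also distorts the chair.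
- **Slow addition.** Three donor oxygens lower the electrophilicity of C2'. Slow addition would force higher temperatures, at which the reagent is consumed by Wurtz-type self-coupling.
- **Stalled ring closure.** Closure may stall while nitrogen stays bound to magnesium.
- **Fallback, from 5 back to 9.** C2'–C3' is made by an indium-mediated Barbier allylation (In powder, allyl bromide, THF). Its cyclic transition state should attack the same Si face and is less sensitive to neighbouring ethers, giving homoallylic sulfinamide F1. N-allylation (NaH, allyl bromide, DMF) gives diene F2. Ring-closing metathesis with the second-generation Grubbs catalyst RuCl2(=CHPh)(H2IMes)(PCy3) in CH2Cl2 gives tetrahydropyridine F3. Diimide reduction of the ring alkene (TsNHNH2, NaOAc) leads to 9.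

**Step 6.**

- **What may go wrong.** The MOM acetal may be partly lost during the acid stage. Enantiomeric purity may also erode through reversible C2'–N1' ionisation on the very electron-rich ring, so purity should be checked on 11 by chiral HPLC.
- **Fallback, from 9 back to 11.** Selectivity is given up. Exhaustive methanolysis (HCl, MeOH, rt) removes both the sulfinyl and MOM groups to give aminophenol F4. Reductive methylation, with formaldehyde added slowly to amine and NaBH(OAc)3 at 0 °C to outrun ring aminomethylation, gives N-methyl phenol F5. O-alkylation of its sodium phenoxide (NaH, MOMCl, THF, 0 °C) restores 11.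

**Step 8.**

- **What may go wrong.** Lithiation may be incomplete, because the methyl ether next to the piperidine must turn its methyl group toward the reacting C–H. Deprotonation could also occur at the position beside the silyl ether, followed by an O-to-C silyl shift. The hindered aryllithium may be slow to acylate. Addition of the released hydroxylamine to the ynone on quench would be harmless, because such an adduct also closes in step 9.
- **Fallback, from 11 back to 17.** Deprotonation is replaced by electrophilic halogenation and palladium chemistry. NIS in MeCN at −20 °C, with one equivalent of TFA to mask the amine, should iodinate the less shielded position and give aryl iodide F6. A carbonylative Sonogashira coupling of F6 with 12 (PdCl2(PPh3)2, Et3N, CO balloon, THF, 40 °C) gives 17.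

**Step 9.**

- **What may go wrong.** A 5-exo closure at the α-carbon may compete. The alkyne may simply be hydrated, leaving a slow final dehydration. Prolonged warm acid may erode C2'.
- **Fallback, from 17 back to 19.** An amine relay fixes the site of attack before O1 is freed. Conjugate addition of Et2NH (EtOH, rt) gives enaminone F7, in which C2 is the only electrophilic carbon. Brief treatment with p-TsOH·H2O in MeOH at rt cleaves the acetal, and the phenol replaces the amine by addition–elimination to give 19.

## Further compounds

F1 | step 5 | (R)-N-{(S)-1-[2-methoxy-4-(methoxymethoxy)-6-(triisopropylsilyloxy)phenyl]but-3-en-1-yl}-2-methylpropane-2-sulfinamide | COc1cc(OCOC)cc(O[Si](C(C)C)(C(C)C)C(C)C)c1[C@H](CC=C)N[S@](=O)C(C)(C)C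
F2 | step 5 | (R)-N-allyl-N-{(S)-1-[2-methoxy-4-(methoxymethoxy)-6-(triisopropylsilyloxy)phenyl]but-3-en-1-yl}-2-methylpropane-2-sulfinamide | COc1cc(OCOC)cc(O[Si](C(C)C)(C(C)C)C(C)C)c1[C@H](CC=C)N(CC=C)[S@](=O)C(C)(C)C
F3 | step 5 | (S)-2-[2-methoxy-4-(methoxymethoxy)-6-(triisopropylsilyloxy)phenyl]-1-[(R)-tert-butylsulfinyl]-1,2,3,6-tetrahydropyridine | COc1cc(OCOC)cc(O[Si](C(C)C)(C(C)C)C(C)C)c1[C@@H]1CC=CCN1[S@](=O)C(C)(C)C
F4 | step 6 | (S)-3-methoxy-4-(piperidin-2-yl)-5-(triisopropylsilyloxy)phenol | COc1cc(O)cc(O[Si](C(C)C)(C(C)C)C(C)C)c1[C@@H]1CCCCN1
F5 | step 6 | (S)-3-methoxy-4-(1-methylpiperidin-2-yl)-5-(triisopropylsilyloxy)phenol | COc1cc(O)cc(O[Si](C(C)C)(C(C)C)C(C)C)c1[C@@H]1CCCCN1C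
F6 | step 8 | (S)-2-[3-iodo-2-methoxy-4-(methoxymethoxy)-6-(triisopropylsilyloxy)phenyl]-1-methylpiperidine | COc1c(I)c(OCOC)cc(O[Si](C(C)C)(C(C)C)C(C)C)c1[C@@H]1CCCCN1C
F7 | step 9 | (E)-3-(diethylamino)-1-{2-methoxy-6-(methoxymethoxy)-3-[(S)-1-methylpiperidin-2-yl]-4-(triisopropylsilyloxy)phenyl}-3-phenylprop-2-en-1-one | COc1c(C(=O)/C=C(/N(CC)CC)c2ccccc2)c(OCOC)cc(O[Si](C(C)C)(C(C)C)C(C)C)c1[C@@H]1CCCCN1C
A1 | alternative 1 | (S)-6-[1-(N-allyl-N-methylamino)but-3-en-1-yl]-7-hydroxy-5-methoxyflavone | COc1c([C@H](CC=C)N(C)CC=C)c(O)cc2oc(-c3ccccc3)cc(=O)c12
A2 | alternative 1 | 7-hydroxy-5-methoxy-4-oxo-2-phenyl-4H-chromene-6-carbaldehyde | COc1c(C=O)c(O)cc2oc(-c3ccccc3)cc(=O)c12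
A3 | alternative 1 | N-methylallylamine | C=CCNC
A4 | alternative 1 | allylboronic acid pinacol ester | C=CCB1OC(C)(C)C(C)(C)O1
A5 | alternative 1 | (S)-7-hydroxy-5-methoxy-6-(1-methyl-1,2,3,6-tetrahydropyridin-2-yl)flavone | COc1c([C@@H]2CC=CCN2C)c(O)cc2oc(-c3ccccc3)cc(=O)c12
A6 | alternative 2 | tert-butyl (S)-2-(5,7-dihydroxy-4-oxo-2-phenyl-4H-chromen-6-yl)piperidine-1-carboxylate | Oc1c([C@@H]2CCCCN2C(=O)OC(C)(C)C)c(O)cc2oc(-c3ccccc3)cc(=O)c12
A7 | alternative 2 | methyl 2-[(S)-1-(tert-butoxycarbonyl)piperidin-2-yl]-3-(2-methyl-4-oxo-6-phenyl-4H-pyran-3-yl)-3-oxopropanoate | COC(=O)C([C@@H]1CCCCN1C(=O)OC(C)(C)C)C(=O)c1c(C)oc(-c2ccccc2)cc1=O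
A8 | alternative 3 | (S)-5-methoxy-6-(1-methylpiperidin-2-yl)-7-(triisopropylsilyloxy)flavone | COc1c([C@@H]2CCCCN2C)c(O[Si](C(C)C)(C(C)C)C(C)C)cc2oc(-c3ccccc3)cc(=O)c12
A9 | alternative 3 | (S)-2-iodo-3-methoxy-4-(1-methylpiperidin-2-yl)-5-(triisopropylsilyloxy)phenol | COc1c(I)c(O)cc(O[Si](C(C)C)(C(C)C)C(C)C)c1[C@@H]1CCCCN1C
A10 | alternative 3 | carbon monoxide | [C-]#[O+]
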